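At 18 h, at one constant temperature, the theta run read 0.0524 M of target, 14.6% of its charge. The zeta run read 0.0230 M, or 47.9% of its charge. So the share fell as the charge rose, and theta had moved little since 0.0511 M at 14 h.

| flask | starting material | catalyst | time |
|---|---|---|---|
| eta | 0.120 M | 0.00360 M |  |
| zeta | 0.0480 M | 0.00360 M |  |
| theta | 0.360 M | 0.00360 M |  |
| alpha | 0.360 M | 0.00180 M | 18 h |

| run | time / h | [target] / M |
|---|---|---|
| eta run | 0.80 | 0.0101 |
| eta run | 2.4 | 0.0202 |
| eta run | 4.6 | 0.0260 |
| eta run | 7.4 | 0.0314 |
| eta run | 11 | 0.0339 |
| eta run | 14 | 0.0347 |
| eta run | 18 | 0.0363 |
| zeta run | 0.80 | 0.0050 |
| zeta run | 2.4 | 0.0120 |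
| zeta run | 4.6 | 0.0149 |
| zeta run | 7.4 | 0.0187 |
| zeta run | 11 | 0.0221 |
| zeta run | 14 | 0.0221 |
| zeta run | 18 | 0.0230 |
| theta run | 0.80 | 0.0197 |
| theta run | 2.4 | 0.0329 |
| theta run | 4.6 | 0.0416 |
| theta run | 7.4 | 0.0476 |
| theta run | 11 | 0.0486 |
| theta run | 14 | 0.0511 |
| theta run | 18 | 0.0524 |

(standard deviation of a reading: 6 × 10⁻⁴ M)

- Overall: starting material -> target, with catalyst as catalyst.
- Constant volume, constant temperature.
- A reading of a species includes what of it is bound.
- An order is taken over about fifteen percent of the charge, up and down.

- reaction order in [starting material] at the outset, round the charge of the eta run, defined at two percent of the starting material turned into target (one fixed amount of target, the same in the runs compared)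
- target in the alpha run at 18 h, as a share of the starting material charged
- which of these the readings show (the catalyst wakes slowly / the catalyst dies by itself / the product speeds the reaction / nothing beyond the main steps / two substrates go astray together / the product ties up the catalyst)

I counted turnovers. I supposed that the catalyst route eats starting material at first order, and that a loss without catalyst eats it in pairs. The two match at a crossover level c, and the target ends at c ln(1 + charge/c). Far above c, raising the charge by a factor adds c times the logarithm of that factor. The 18 h readings of eta and theta, taken as end values, thus gave c near 0.0147 M. Put back into the theta reading, this became 0.0162 M. Dividing by the catalyst gave the turnover budget, the turnovers each catalyst makes while the loss cuts the starting material by a factor e: 4.49.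

Next came the clock. The first eta reading, 0.0101 M at 0.80 h, divided by that time and by the charge, gave a first-order rate of 0.105 /h, which I scaled with catalyst. The target at a given time is then c ln(1 + (charge/c)(1 − e^(−rate × time))). The alpha run has half the catalyst, so its c is 0.00808 M, and this gave 7.50% at 18 h.

The clock was the weak link. That rate used the charge, but at 0.80 h the law leaves 0.0567 M of starting material in eta. So I inverted the time law at that reading. Reforged, the rate was 0.155 /h, and alpha came to 7.95%. The same inversion of the first readings gave 0.163 /h for zeta and 0.141 /h for theta. An order of one would keep this rate flat, so its drift gave orders of 0.950 from zeta to eta and 0.914 from eta to theta, and I put the order at eta between them.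

The forecast gave an order of 0.87, 8.9% and two substrates go astray together, saying “Competing routes fit well”. Its alpha value stood above my 7.95%.

The flask gave an order of 0.91, 8.34% and two substrates go astray together, and the forecast held on each.

    catalyst + starting material ⇌ catalyst-substrate complex, settled at all times (1.000 /M)
    catalyst-substrate complex → target + catalyst (45.00 /h)
    2 starting material → homo dimer (4.248 /M/h)

The alpha run's 8.34% at 18 h is 16.7 turnovers per catalyst, or 3.71 budgets of 4.49, and this is more than the 14.6 read in theta at the same charge. The alpha yield was lost to the pairing of starting material into homo dimer. The same run without that loss gives 70.0%, a gain of 62 percentage points and 67% of what is missing. Counted the same way, that run makes 140 turnovers per catalyst.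

The readings were generated by integration for an exercise.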